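## Retrosynthetic overview

1. Target 24 ⇒ seco epoxy aldehyde 21. The last step closes C6–C7 by intramolecular Nozaki–Hiyama–Kishi (NHK) addition of a β-(methoxycarbonyl)alkenyl chromium unit, in which the enoate β-carbon acts as the nucleophile, to the C6 aldehyde. The ten-membered carbocycle forms first; the butenolide then closes in the same flask by lactonisation of the new C6 alkoxide onto the cis ester. The epoxide is already in place.
2. 21 ⇒ allylic alcohol 19 (Sharpless epoxidation, then oxidation). The tetrasubstituted (Z)-iodo enoate carrying C13 ⇒ γ-hydroxy ynoate 14 by alkoxide-directed iodo-aldol reaction with formaldehyde.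
3. 14 ⇒ aldehyde 12 + methyl propiolate (asymmetric alkynylation sets C8). 12 ⇒ (Z)-vinyl iodide 9 + a two-carbon zinc reagent (Negishi coupling).
4. 9 ⇒ propargylic alcohol 5 (trans-hydroalumination/iodination fixes the 1(10)-Z alkene) ⇒ but-2-ynal + senecioate silyl dienolate (asymmetric vinylogous Mukaiyama aldol sets C2 and the E C4=C5 alkene).

Assumption: positions are cited with germacrane numbering (C6 lactone carbinol, C7=C11 butenolide alkene, C8 methacrylate carbinol, C12 lactone carbonyl, C13 acetoxymethyl). For each chiral catalyst the enantiomer written is taken to give the drawn configuration; its mirror-image form is used should the sense prove opposite.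

## Route

Step 1
Reactants: 1 methyl 3-methylbut-2-enoate
Product: 3 tert-butyl[(1-methoxy-3-methylbuta-1,3-dien-1-yl)oxy]dimethylsilane, via lithium dienolate 2 (not isolated)
Conditions: LiN(iPr)2, THF, −78 °C; TBSCl, DMPU, −78 °C→rt; distil
Reagents that add atoms: tert-butyldimethylsilyl chloride, CC(C)(C)[Si](C)(C)Cl
Why: Kinetic γ-deprotonation of the senecioate gives the extended lithium dienolate, which is silylated on oxygen (silyl dienol ether formation); no stereocentre is formed and the ketene-acetal geometry is inconsequential.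

Step 2
Reactants: 3 silyl dienolate; 4 but-2-ynal
Product: 5 methyl (2E,5S)-5-hydroxy-3-methyloct-2-en-6-ynoate
Conditions: SiCl4 (1.1 equiv), (S,S)-Denmark binaphthyldiamine bisphosphoramide (5 mol %), iPr2NEt (10 mol %), CH2Cl2, −78 °C; aq. NaHCO3/KF
Reagents that add atoms: none
Why: Lewis-base-activated SiCl4 vinylogous Mukaiyama aldol (Denmark): the dienolate attacks through its γ-carbon on the si face of the ynal inside the chiral phosphoramide-bound silicon cation, giving the (E)-enoate and the 5S carbinol (C2 of the target).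

Step 3
Reactants: 5 hydroxy enynoate
Product: 7 (2E,5S,6Z)-7-iodo-3-methylocta-2,6-diene-1,5-diol, via alkenylalanate 6 (not isolated)
Conditions: NaAlH2(OCH2CH2OMe)2 (4 equiv), THF, 0 °C→rt; then I2, THF, −78→0 °C; Rochelle salt work-up
Reagents that add atoms: iodine, II
Why: The aluminium hydride reduces the enoate 1,2 to the allylic alcohol and, through the propargylic alkoxide, delivers hydride trans across the alkyne with aluminium on the distal carbon; iodinolysis with retention gives the (Z)-iodide (I cis to the carbinol carbon) and leaves the stereocentre untouched.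

Step 4
Reactants: 7 iodo diol
Product: 9 (2Z,4S,6E)-8-[(tert-butyldiphenylsilyl)oxy]-2-iodo-6-methylocta-2,6-dien-4-yl acetate, via mono-TBDPS ether 8 (not isolated)
Conditions: TBDPSCl (1.05 equiv), imidazole, CH2Cl2, 0 °C; then Ac2O, Et3N, DMAP (cat.), rt
Reagents that add atoms: tert-butyldiphenylsilyl chloride, CC(C)(C)[Si](Cl)(c1ccccc1)c1ccccc1; acetic anhydride, CC(=O)OC(C)=O
Why: Steric selectivity puts the silyl group on the primary allylic hydroxyl only, and the remaining secondary hydroxyl is then acetylated to install the C2 acetate of the target (one-pot sequential protection/acylation).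

Step 5
Reactants: 9 vinyl iodide; 10 (1,3-dioxolan-2-ylmethyl)zinc bromide (0.5 M in THF)
Product: 11 (2E,5S,6Z)-1-[(tert-butyldiphenylsilyl)oxy]-8-(1,3-dioxolan-2-yl)-3,7-dimethylocta-2,6-dien-5-yl acetate
Conditions: Pd(OAc)2 (5 mol %), SPhos (10 mol %), THF, 40 °C
Reagents that add atoms: none
Why: Negishi sp2–sp3 cross-coupling proceeds with retention of alkene geometry, so the new CH2 (C9) ends cis to C2 and the Z trisubstituted 1(10) alkene is fixed.

Step 6
Reactants: 11 dioxolane
Product: 12 (2E,5S,6Z)-1-[(tert-butyldiphenylsilyl)oxy]-3,7-dimethyl-9-oxonona-2,6-dien-5-yl acetate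
Conditions: LiBF4, MeCN/H2O (50:1), 40 °C; used crude
Reagents that add atoms: water, O
Why: Mild Lewis-acid acetal hydrolysis frees the β,γ-unsaturated aldehyde (C8) without moving the alkene into conjugation or cleaving the silyl ether or acetate.

Step 7
Reactants: 12 aldehyde; 13 methyl propiolate
Product: 14 methyl (4S,6Z,8S,10E)-8-(acetyloxy)-12-[(tert-butyldiphenylsilyl)oxy]-4-hydroxy-6,10-dimethyldodeca-6,10-dien-2-ynoate
Conditions: Me2Zn (3 equiv), (R,R)-ProPhenol (20 mol %), Ph3P=O (40 mol %), toluene, 4 °C; aq. NH4Cl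
Reagents that add atoms: none
Why: Zinc–ProPhenol-catalysed asymmetric alkynylation: the methylzinc acetylide of 13 adds to the re face of the aldehyde in the dinuclear zinc pocket, setting 4S (C8 of the target) under catalyst control.

Step 8
Reactants: 14 γ-hydroxy ynoate
Product: 16 methyl (2Z,4S,6Z,8S,10E)-8-(acetyloxy)-12-[(tert-butyldiphenylsilyl)oxy]-4-hydroxy-2-(hydroxymethyl)-3-iodo-6,10-dimethyldodeca-2,6,10-trienoate, via magnesium iodoallenolate 15 (not isolated)
Conditions: MeMgI (1.0 equiv), CH2Cl2/Et2O, −78 °C; MgI2 (2 equiv), CH2O (monomer, THF solution), −78→−30 °C; aq. NH4Cl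
Reagents that add atoms: magnesium diiodide, [Mg+2].[I-].[I-]; formaldehyde, C=O
Why: Proposed new method: iodide adds to the ynoate β-carbon (C7) to give a magnesium β-iodoallenolate, and the C8 magnesium alkoxide binds formaldehyde and hands it to the allenolate α-carbon (C11) through a seven-membered chelate on the C8 side, so CH2OH ends cis to C8 and iodine cis to CO2Me (Z); the unwanted E isomer would lactonise onto the C8 hydroxyl and is removed by chromatography; the closest known reaction is the MgI2- or Et2AlI-mediated β-iodo Morita–Baylis–Hillman (iodo-aldol) reaction of alkynoates with aldehydes.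

Step 9
Reactants: 16 iodo diol
Product: 18 methyl (2Z,4S,6Z,8S,10E)-8-(acetyloxy)-2-[(acetyloxy)methyl]-12-[(tert-butyldiphenylsilyl)oxy]-3-iodo-6,10-dimethyl-4-[(2-methylprop-2-enoyl)oxy]dodeca-2,6,10-trienoate, via monoacetate 17 (not isolated)
Conditions: AcCl (1.05 equiv), 2,4,6-collidine, CH2Cl2, −78 °C; then methacryloyl chloride, pyridine, 0 °C→rt
Reagents that add atoms: acetyl chloride, CC(=O)Cl; methacryloyl chloride, C=C(C)C(=O)Cl
Why: Acetyl chloride/collidine at low temperature acylates the primary allylic hydroxyl (C13) selectively, and methacryloyl chloride then esterifies the hindered secondary C8 hydroxyl (sequential acylation; nucleophilic amine catalysts are avoided because of the β-iodo enoate).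

Step 10
Reactants: 18 silyl ether
Product: 19 methyl (2Z,4S,6Z,8S,10E)-8-(acetyloxy)-2-[(acetyloxy)methyl]-12-hydroxy-3-iodo-6,10-dimethyl-4-[(2-methylprop-2-enoyl)oxy]dodeca-2,6,10-trienoate
Conditions: HF·pyridine, pyridine, THF, 0 °C→rt
Reagents that add atoms: none
Why: Fluoride-mediated Si–O cleavage removes the TBDPS ether while the esters, vinyl iodide and alkenes survive.

Step 11
Reactants: 19 allylic alcohol
Product: 20 methyl (2Z,4S,6Z,8S)-8-(acetyloxy)-2-[(acetyloxy)methyl]-9-[(2R,3R)-3-(hydroxymethyl)-2-methyloxiran-2-yl]-3-iodo-6-methyl-4-[(2-methylprop-2-enoyl)oxy]nona-2,6-dienoate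
Conditions: Ti(OiPr)4 (20 mol %), D-(−)-diethyl tartrate (25 mol %), t-BuOOH, 4 Å MS, CH2Cl2, −20 °C
Reagents that add atoms: tert-butyl hydroperoxide, CC(C)(C)OO
Why: Sharpless asymmetric epoxidation: the titanium–D-(−)-tartrate complex oxidises only the alkene of the free primary allylic alcohol, on the face that gives the (2R,3R)-epoxy alcohol (C4 R, C5 R) under reagent control, as for geraniol-type E-allylic alcohols.

Step 12
Reactants: 20 epoxy alcohol
Product: 21 methyl (2Z,4S,6Z,8S)-8-(acetyloxy)-2-[(acetyloxy)methyl]-9-[(2R,3S)-3-formyl-2-methyloxiran-2-yl]-3-iodo-6-methyl-4-[(2-methylprop-2-enoyl)oxy]nona-2,6-dienoate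
Conditions: Dess–Martin periodinane, NaHCO3, CH2Cl2, 0 °C→rt; used at once
Reagents that add atoms: none
Why: Buffered Dess–Martin oxidation converts the primary epoxy alcohol into the α,β-epoxy aldehyde without epimerisation (the C5 descriptor changes to S by priority only).

Step 13
Reactants: 21 seco epoxy aldehyde
Product: 24 (1(10)Z,2S,4R,5R,6S,8S)-2,13-bis(acetyloxy)-4,5-epoxy-8-[(2-methylprop-2-enoyl)oxy]germacra-1(10),7(11)-dien-12,6-olide (CNP0268364.3), via alkenylchromium dichloride 22 (not isolated), via ring-closed chromium alkoxide 23 (not isolated)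
Conditions: CrCl2 (10 equiv), NiCl2 (2 mol %), DMSO/THF 3:1, syringe-pump addition to 0.002 M, rt; aq. NH4Cl
Reagents that add atoms: none
Why: Nozaki–Hiyama–Kishi macrocyclisation: zerovalent nickel inserts into the C–I bond and transmetalation to trivalent chromium gives a configurationally stable β-(methoxycarbonyl)alkenylchromium, which adds to the aldehyde anti to the epoxide C5–O bond with the chromium-bound oxygen on the periphery of the ten-membered transition state (6S, H-5/H-6 anti), and the alkoxide then lactonises onto the cis ester to form the butenolide.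

## Compound list

1 | methyl 3-methylbut-2-enoate | COC(=O)C=C(C)C | starting material
2 | lithium dienolate of 1 (lithium 1-methoxy-3-methylbuta-1,3-dien-1-olate) | [Li+].C=C(C)C=C([O-])OC | intermediate (not isolated)
3 | tert-butyl[(1-methoxy-3-methylbuta-1,3-dien-1-yl)oxy]dimethylsilane (ketene-acetal E/Z mixture) | C=C(C)C=C(OC)O[Si](C)(C)C(C)(C)C | intermediate
4 | but-2-ynal | CC#CC=O | starting material
5 | methyl (2E,5S)-5-hydroxy-3-methyloct-2-en-6-ynoate | CC#C[C@@H](O)C/C(C)=C/C(=O)OC | intermediate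
6 | disodium alkenylalanate (idealised cyclic oxaaluminate, Al on C7, C1 as alkoxide) | [Na+].[Na+].C/C1=C/[C@H](C/C(C)=C/C[O-])O[Al-]1(OCCOC)OCCOC | intermediate (not isolated)
7 | (2E,5S,6Z)-7-iodo-3-methylocta-2,6-diene-1,5-diol | C/C(I)=C/[C@@H](O)C/C(C)=C/CO | intermediate
8 | (2Z,4S,6E)-8-[(tert-butyldiphenylsilyl)oxy]-2-iodo-6-methylocta-2,6-dien-4-ol | C/C(I)=C/[C@@H](O)C/C(C)=C/CO[Si](c1ccccc1)(c1ccccc1)C(C)(C)C | intermediate (not isolated)
9 | (2Z,4S,6E)-8-[(tert-butyldiphenylsilyl)oxy]-2-iodo-6-methylocta-2,6-dien-4-yl acetate | C/C(I)=C/[C@@H](OC(C)=O)C/C(C)=C/CO[Si](c1ccccc1)(c1ccccc1)C(C)(C)C | intermediate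
10 | (1,3-dioxolan-2-ylmethyl)zinc bromide | Br[Zn]CC1OCCO1 | starting material
11 | (2E,5S,6Z)-1-[(tert-butyldiphenylsilyl)oxy]-8-(1,3-dioxolan-2-yl)-3,7-dimethylocta-2,6-dien-5-yl acetate | C(C1OCCO1)/C(C)=C\[C@@H](OC(C)=O)C/C(C)=C/CO[Si](c1ccccc1)(c1ccccc1)C(C)(C)C | intermediate
12 | (2E,5S,6Z)-1-[(tert-butyldiphenylsilyl)oxy]-3,7-dimethyl-9-oxonona-2,6-dien-5-yl acetate | O=CC/C(C)=C\[C@@H](OC(C)=O)C/C(C)=C/CO[Si](c1ccccc1)(c1ccccc1)C(C)(C)C | intermediate
13 | methyl propiolate | C#CC(=O)OC | starting material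
14 | methyl (4S,6Z,8S,10E)-8-(acetyloxy)-12-[(tert-butyldiphenylsilyl)oxy]-4-hydroxy-6,10-dimethyldodeca-6,10-dien-2-ynoate | COC(=O)C#C[C@@H](O)C/C(C)=C\[C@@H](OC(C)=O)C/C(C)=C/CO[Si](c1ccccc1)(c1ccccc1)C(C)(C)C | intermediate
15 | magnesium β-iodoallenolate of 14 (C8 alkoxide and ester enolate both as O–MgI; allene axis undefined) | COC(O[Mg]I)=C=C(I)[C@@H](O[Mg]I)C/C(C)=C\[C@@H](OC(C)=O)C/C(C)=C/CO[Si](c1ccccc1)(c1ccccc1)C(C)(C)C | intermediate (not isolated)
16 | methyl (2Z,4S,6Z,8S,10E)-8-(acetyloxy)-12-[(tert-butyldiphenylsilyl)oxy]-4-hydroxy-2-(hydroxymethyl)-3-iodo-6,10-dimethyldodeca-2,6,10-trienoate | COC(=O)/C(CO)=C(\I)[C@@H](O)C/C(C)=C\[C@@H](OC(C)=O)C/C(C)=C/CO[Si](c1ccccc1)(c1ccccc1)C(C)(C)C | intermediate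
17 | methyl (2Z,4S,6Z,8S,10E)-8-(acetyloxy)-2-[(acetyloxy)methyl]-12-[(tert-butyldiphenylsilyl)oxy]-4-hydroxy-3-iodo-6,10-dimethyldodeca-2,6,10-trienoate | COC(=O)/C(COC(C)=O)=C(\I)[C@@H](O)C/C(C)=C\[C@@H](OC(C)=O)C/C(C)=C/CO[Si](c1ccccc1)(c1ccccc1)C(C)(C)C | intermediate (not isolated)
18 | methyl (2Z,4S,6Z,8S,10E)-8-(acetyloxy)-2-[(acetyloxy)methyl]-12-[(tert-butyldiphenylsilyl)oxy]-3-iodo-6,10-dimethyl-4-[(2-methylprop-2-enoyl)oxy]dodeca-2,6,10-trienoate | COC(=O)/C(COC(C)=O)=C(\I)[C@@H](OC(=O)C(C)=C)C/C(C)=C\[C@@H](OC(C)=O)C/C(C)=C/CO[Si](c1ccccc1)(c1ccccc1)C(C)(C)C | intermediate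
19 | methyl (2Z,4S,6Z,8S,10E)-8-(acetyloxy)-2-[(acetyloxy)methyl]-12-hydroxy-3-iodo-6,10-dimethyl-4-[(2-methylprop-2-enoyl)oxy]dodeca-2,6,10-trienoate | COC(=O)/C(COC(C)=O)=C(\I)[C@@H](OC(=O)C(C)=C)C/C(C)=C\[C@@H](OC(C)=O)C/C(C)=C/CO | intermediate
20 | methyl (2Z,4S,6Z,8S)-8-(acetyloxy)-2-[(acetyloxy)methyl]-9-[(2R,3R)-3-(hydroxymethyl)-2-methyloxiran-2-yl]-3-iodo-6-methyl-4-[(2-methylprop-2-enoyl)oxy]nona-2,6-dienoate | COC(=O)/C(COC(C)=O)=C(\I)[C@@H](OC(=O)C(C)=C)C/C(C)=C\[C@@H](OC(C)=O)C[C@@]1(C)O[C@@H]1CO | intermediate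
21 | methyl (2Z,4S,6Z,8S)-8-(acetyloxy)-2-[(acetyloxy)methyl]-9-[(2R,3S)-3-formyl-2-methyloxiran-2-yl]-3-iodo-6-methyl-4-[(2-methylprop-2-enoyl)oxy]nona-2,6-dienoate | COC(=O)/C(COC(C)=O)=C(\I)[C@@H](OC(=O)C(C)=C)C/C(C)=C\[C@@H](OC(C)=O)C[C@@]1(C)O[C@@H]1C=O | intermediate
22 | alkenylchromium dichloride from 21 (CrCl2 in place of iodine at C7, geometry retained) | COC(=O)/C(COC(C)=O)=C(\[Cr](Cl)Cl)[C@@H](OC(=O)C(C)=C)C/C(C)=C\[C@@H](OC(C)=O)C[C@@]1(C)O[C@@H]1C=O | intermediate (not isolated)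
23 | ring-closed chromium alkoxide: ten-membered carbocycle, 6S O–CrCl2, exocyclic C7=C11(CH2OAc)CO2Me with the ester cis to C6 | C=C(C)C(=O)O[C@H]1C/C(C)=C\[C@@H](OC(C)=O)C[C@@]2(C)O[C@@H]2[C@@H](O[Cr](Cl)Cl)/C1=C(/COC(C)=O)C(=O)OC | intermediate (not isolated)
24 | (1(10)Z,2S,4R,5R,6S,8S)-2,13-bis(acetyloxy)-4,5-epoxy-8-[(2-methylprop-2-enoyl)oxy]germacra-1(10),7(11)-dien-12,6-olide | C=C(C)C(=O)O[C@H]1C/C(C)=C\[C@@H](OC(C)=O)C[C@@]2(C)O[C@@H]2[C@H]2OC(=O)C(COC(C)=O)=C12 | target

## Step count and risks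

Total steps: 13. Longest linear sequence: 13 steps (1 → 24); the route is fully linear and the other inputs (4, 10, 13) are commercial.

Steps most likely to fail:

**Step 13 (macrocyclising NHK/lactonisation).** The risks are β-elimination of the C8 methacrylate from the alkenyl metal species (allene formation), protodeiodination of the hindered tetrasubstituted alkenyl metal, and the wrong face at C6. The fallback keeps the ring closure but carries the C8 oxygen as a free hydroxyl, which becomes a non-leaving chromium alkoxide, and moves the methacrylation to the end. It sets out from monoacetate 17, which is isolated instead of being methacrylated. HF·pyridine gives the dihydroxy iodo enoate F1. Sharpless epoxidation with D-(−)-diethyl tartrate touches only the primary allylic alcohol and gives the epoxy diol F2. TEMPO/PhI(OAc)2 oxidises only the primary alcohol to the hydroxy epoxy aldehyde F3. CrCl2/NiCl2 under high dilution then gives the 8-hydroxy macrolactone F4, and methacryloyl chloride/pyridine returns to the route at 24. This fallback does not correct a wrong C6 configuration.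

**Step 8 (directed iodo-aldol).** The risk is that formaldehyde is delivered from the iodine side, giving the E isomer, which lactonises onto C8. The fallback ties the one-carbon electrophile to the C8 oxygen so that the geometry is ring-enforced. It sets out from 14. Formic acetic anhydride/pyridine gives the formate ester F5. MgI2 in CH2Cl2 adds iodide at C7, and the allenolate acylates itself on the tethered formate (five-membered ring) to give the iodo dihydrofuranol F6, in which C13 and the C8 oxygen are necessarily cis. NaBH4/CeCl3·7H2O in MeOH at −40 °C reduces the ring-opened hydroxy aldehyde and returns to the route at 16.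

**Step 7 (asymmetric alkynylation of an enolisable β,γ-unsaturated aldehyde).** The risks are low enantioselectivity and alkene migration. The fallback sets C8 by reagent-controlled ketone reduction instead. It sets out from 12. The lithium acetylide of 13 (LiN(SiMe3)2, THF, −78 °C) gives the epimeric propargylic alcohol F7. Dess–Martin periodinane gives the ynone F8. Midland reduction with (S)-Alpine-Borane, in which the alkynyl group acts as the small substituent, gives the 4S alcohol and returns to the route at 14.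

## Further compounds

F1 | step 13 | methyl (2Z,4S,6Z,8S,10E)-8-(acetyloxy)-2-[(acetyloxy)methyl]-4,12-dihydroxy-3-iodo-6,10-dimethyldodeca-2,6,10-trienoate | COC(=O)/C(COC(C)=O)=C(\I)[C@@H](O)C/C(C)=C\[C@@H](OC(C)=O)C/C(C)=C/CO
F2 | step 13 | methyl (2Z,4S,6Z,8S)-8-(acetyloxy)-2-[(acetyloxy)methyl]-4-hydroxy-9-[(2R,3R)-3-(hydroxymethyl)-2-methyloxiran-2-yl]-3-iodo-6-methylnona-2,6-dienoate | COC(=O)/C(COC(C)=O)=C(\I)[C@@H](O)C/C(C)=C\[C@@H](OC(C)=O)C[C@@]1(C)O[C@@H]1CO
F3 | step 13 | methyl (2Z,4S,6Z,8S)-8-(acetyloxy)-2-[(acetyloxy)methyl]-9-[(2R,3S)-3-formyl-2-methyloxiran-2-yl]-4-hydroxy-3-iodo-6-methylnona-2,6-dienoate | COC(=O)/C(COC(C)=O)=C(\I)[C@@H](O)C/C(C)=C\[C@@H](OC(C)=O)C[C@@]1(C)O[C@@H]1C=O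
F4 | step 13 | (1(10)Z,2S,4R,5R,6S,8S)-2,13-bis(acetyloxy)-4,5-epoxy-8-hydroxygermacra-1(10),7(11)-dien-12,6-olide | O[C@H]1C/C(C)=C\[C@@H](OC(C)=O)C[C@@]2(C)O[C@@H]2[C@H]2OC(=O)C(COC(C)=O)=C12
F5 | step 8 | methyl (4S,6Z,8S,10E)-8-(acetyloxy)-12-[(tert-butyldiphenylsilyl)oxy]-4-(formyloxy)-6,10-dimethyldodeca-6,10-dien-2-ynoate | COC(=O)C#C[C@@H](OC=O)C/C(C)=C\[C@@H](OC(C)=O)C/C(C)=C/CO[Si](c1ccccc1)(c1ccccc1)C(C)(C)C
F6 | step 8 | methyl (5S)-5-[(2Z,4S,6E)-4-(acetyloxy)-8-[(tert-butyldiphenylsilyl)oxy]-2,6-dimethylocta-2,6-dien-1-yl]-2-hydroxy-4-iodo-2,5-dihydrofuran-3-carboxylate (anomer mixture) | COC(=O)C1=C(I)[C@H](C/C(C)=C\[C@@H](OC(C)=O)C/C(C)=C/CO[Si](c2ccccc2)(c2ccccc2)C(C)(C)C)OC1O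
F7 | step 7 | methyl (6Z,8S,10E)-8-(acetyloxy)-12-[(tert-butyldiphenylsilyl)oxy]-4-hydroxy-6,10-dimethyldodeca-6,10-dien-2-ynoate (C4 epimer mixture) | COC(=O)C#CC(O)C/C(C)=C\[C@@H](OC(C)=O)C/C(C)=C/CO[Si](c1ccccc1)(c1ccccc1)C(C)(C)C
F8 | step 7 | methyl (6Z,8S,10E)-8-(acetyloxy)-12-[(tert-butyldiphenylsilyl)oxy]-6,10-dimethyl-4-oxododeca-6,10-dien-2-ynoate | COC(=O)C#CC(=O)C/C(C)=C\[C@@H](OC(C)=O)C/C(C)=C/CO[Si](c1ccccc1)(c1ccccc1)C(C)(C)C
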